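**Retrosynthetic overview**
- The ten-membered carbocycle is formed last, by ring-closing metathesis that makes the (Z)-C4=C5 alkene from a butanolide carrying a C6 vinyl group and a C4 isopropenyl end.
- The trans-butanolide is formed just before, by lactonisation of the C6 hydroxyl onto an α-methylene ester once the C8 alcohol carries the isovalerate.
- Key disconnection C7–C8: intermolecular indium-mediated Barbier allylation of a C8 aldehyde (C8–C10, C1–C4) with a (Z)-2-(bromomethyl)-2-enoate (C5–C7, C11–C13), which sets C7 and C8.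
- Aldehyde fragment: (S)-lactic acid (alkylation of its pivalaldehyde acetal sets C10), Weinreb amide, 3-methylbut-3-enyl Grignard reagent.
- Bromide fragment: (R)-but-3-ene-1,2-diol (C6) and methyl propiolate, via a Baylis–Hillman-type adduct and SN2' bromination.

Convention and assumption: C1–C13 in the text are the germacrane positions of the target (lactone oxygen on C6, isovalerate on C8, tertiary alcohol C10, ketone C1); compound 23 is carried as a mixture of carbinol epimers because that centre is removed in step 13.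

**Aldehyde fragment (steps 1–8)**

Step 1
Reactants: 1 (S)-lactic acid; 2 pivalaldehyde
Product: 3 (2S,5S)-2-tert-butyl-5-methyl-1,3-dioxolan-4-one
Conditions: TsOH·H2O (cat.), H2SO4 (cat.), pentane, reflux, Dean–Stark; recrystallisation from Et2O/pentane, −78 °C
Reagents that add atoms: none
Why: Acid-catalysed acetalisation with water removal gives the dioxolanone, whose cis isomer crystallises, so the lactate configuration is stored in the new acetal centre (self-regeneration of stereocentres).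

Step 2
Reactants: 3 (2S,5S)-2-tert-butyl-5-methyl-1,3-dioxolan-4-one; 4 allyl bromide
Product: 6 (2S,5R)-2-tert-butyl-5-methyl-5-(prop-2-en-1-yl)-1,3-dioxolan-4-one, via lithium enolate 5 (not isolated)
Conditions: LiN(iPr)2, THF, −78 °C; then 4, −78 → −30 °C
Reagents that add atoms: none
Why: Diastereoselective enolate alkylation: the planar enolate is attacked by allyl bromide on the face opposite the tert-butyl group, so allyl replaces H with retention and the future C10 is set as R.

Step 3
Reactants: 6 (2S,5R)-2-tert-butyl-5-methyl-5-(prop-2-en-1-yl)-1,3-dioxolan-4-one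
Product: 8 (2S,5R)-2-tert-butyl-5-methyl-5-(2-oxoethyl)-1,3-dioxolan-4-one, via ozonide 7 (not isolated)
Conditions: O3, CH2Cl2, −78 °C; then PPh3, −78 °C → rt
Reagents that add atoms: ozone, [O-][O+]=O
Why: Ozonolysis with reductive work-up cleaves the only alkene present to the aldehyde without touching the quaternary centre.

Step 4
Reactants: 8 (2S,5R)-2-tert-butyl-5-methyl-5-(2-oxoethyl)-1,3-dioxolan-4-one
Product: 10 (3R)-3-hydroxy-3-methyloxolan-2-one, via hydroxyethyl dioxolanone 9 (not isolated)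
Conditions: NaBH4 (0.3 equiv), MeOH, 0 °C; then TsOH·H2O (cat.), CH2Cl2, rt
Reagents that add atoms: none
Why: Chemoselective borohydride reduction of the aldehyde is followed by translactonisation of the new primary alcohol onto the activated acetal ester, which closes the five-membered lactone and expels pivalaldehyde.

Step 5
Reactants: 10 (3R)-3-hydroxy-3-methyloxolan-2-one
Product: 11 (2R)-2,4-dihydroxy-N-methoxy-N,2-dimethylbutanamide
Conditions: MeNH(OMe)·HCl, iPrMgCl, THF, −20 → 0 °C
Reagents that add atoms: N,O-dimethylhydroxylamine hydrochloride, CNOC.Cl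
Why: Aminolysis of the lactone by the magnesium amide gives the Weinreb amide, which is silylated at once to prevent relactonisation.

Step 6
Reactants: 11 (2R)-2,4-dihydroxy-N-methoxy-N,2-dimethylbutanamide
Product: 12 (2R)-N-methoxy-N,2-dimethyl-2,4-bis[(triethylsilyl)oxy]butanamide
Conditions: Et3SiOTf (2.5 equiv), 2,6-lutidine, CH2Cl2, −78 → 0 °C
Reagents that add atoms: triethylsilyl trifluoromethanesulfonate, CC[Si](CC)(CC)OS(=O)(=O)C(F)(F)F
Why: The silyl triflate is reactive enough to silylate the tertiary as well as the primary hydroxyl (silyl ether protection).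

Step 7
Reactants: 12 (2R)-N-methoxy-N,2-dimethyl-2,4-bis[(triethylsilyl)oxy]butanamide; 13 4-bromo-2-methylbut-1-ene
Product: 15 (6R)-2,6-dimethyl-6,8-bis[(triethylsilyl)oxy]oct-1-en-5-one, via Grignard reagent 14 (not isolated)
Conditions: 13, Mg, THF, rt; then 12, THF, 0 °C → rt; aq. NH4Cl
Reagents that add atoms: none
Why: Weinreb ketone synthesis: the Grignard reagent adds once because the magnesium chelate of the tetrahedral adduct survives until work-up, giving the C1 ketone with the C2–C4 chain.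

Step 8
Reactants: 15 (6R)-2,6-dimethyl-6,8-bis[(triethylsilyl)oxy]oct-1-en-5-one
Product: 16 (3R)-3,7-dimethyl-4-oxo-3-[(triethylsilyl)oxy]oct-7-enal
Conditions: (COCl)2, DMSO, CH2Cl2, −78 → −40 °C; then Et3N, −78 °C → rt
Reagents that add atoms: none
Why: Under Swern conditions a primary triethylsilyl ether is cleaved and oxidised directly to the aldehyde while the hindered tertiary silyl ether stays, which avoids a free γ-hydroxy ketone.

**Bromide fragment (steps 9–13)**

Step 9
Reactants: 17 (2R)-but-3-ene-1,2-diol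
Product: 18 (2R)-1,2-bis[(tert-butyldimethylsilyl)oxy]but-3-ene
Conditions: TBSCl (2.5 equiv), imidazole, DMF, rt
Reagents that add atoms: tert-butyldimethylsilyl chloride, CC(C)(C)[Si](C)(C)Cl
Why: Standard imidazole-promoted silylation of both hydroxyls; the stereocentre is not involved.

Step 10
Reactants: 18 (2R)-1,2-bis[(tert-butyldimethylsilyl)oxy]but-3-ene
Product: 19 (2R)-2-[(tert-butyldimethylsilyl)oxy]but-3-en-1-ol
Conditions: HF·pyridine, pyridine, THF, 0 °C
Reagents that add atoms: none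
Why: Buffered HF·pyridine removes the less hindered primary silyl ether much faster than the secondary one (sterically controlled desilylation).

Step 11
Reactants: 19 (2R)-2-[(tert-butyldimethylsilyl)oxy]but-3-en-1-ol
Product: 20 (2R)-2-[(tert-butyldimethylsilyl)oxy]but-3-enal
Conditions: Dess–Martin periodinane, NaHCO3, CH2Cl2, 0 °C; used crude at once
Reagents that add atoms: none
Why: Dess–Martin oxidation is fast and non-basic, so the epimerisable α-silyloxy β,γ-unsaturated aldehyde is formed without loss of configuration or alkene migration.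

Step 12
Reactants: 20 (2R)-2-[(tert-butyldimethylsilyl)oxy]but-3-enal; 21 methyl propiolate
Product: 23 methyl (4R)-4-[(tert-butyldimethylsilyl)oxy]-3-hydroxy-2-methylidenehex-5-enoate (3-epimer mixture), via vinylalane 22 (not isolated)
Conditions: 21, iBu2AlH, N-methylmorpholine N-oxide, THF, 0 °C; then 20, 0 °C → rt
Reagents that add atoms: none
Why: Vinylalumination: conjugate hydroalumination of the propiolate gives an α-aluminoacrylate that adds to the aldehyde, a non-basic equivalent of the Morita–Baylis–Hillman reaction that spares the sensitive aldehyde.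

Step 13
Reactants: 23 methyl (4R)-4-[(tert-butyldimethylsilyl)oxy]-3-hydroxy-2-methylidenehex-5-enoate
Product: 24 methyl (2Z,4R)-2-(bromomethyl)-4-[(tert-butyldimethylsilyl)oxy]hexa-2,5-dienoate
Conditions: NBS, Me2S, CH2Cl2, 0 °C → rt
Reagents that add atoms: N-bromosuccinimide, O=C1CCC(=O)N1Br
Why: Corey–Kim-type activation of the allylic alcohol and SN2' attack of bromide give the rearranged primary allylic bromide with the chain trans to the ester (the Z isomer), and both carbinol epimers converge.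

**Fragment union and endgame (steps 14–17)**

Step 14
Reactants: 16 (3R)-3,7-dimethyl-4-oxo-3-[(triethylsilyl)oxy]oct-7-enal; 24 methyl (2Z,4R)-2-(bromomethyl)-4-[(tert-butyldimethylsilyl)oxy]hexa-2,5-dienoate
Product: 26 methyl (3R,4R,6R)-3-[(1R)-1-[(tert-butyldimethylsilyl)oxy]prop-2-en-1-yl]-4-hydroxy-6,10-dimethyl-2-methylidene-7-oxo-6-[(triethylsilyl)oxy]undec-10-enoate, via allylindium reagent 25 (not isolated)
Conditions: In powder (2 equiv), THF/H2O (1:1), rt
Reagents that add atoms: none
Why: Barbier-type carbonyl allylation joining the two fragments at C7–C8: the (Z)-allylindium reacts at its γ-carbon through a chair Zimmerman–Traxler transition state to give the 7,8-syn alcohol, and with H-6 eclipsing the alkene (A(1,3) strain) the aldehyde is expected to add anti to the bulky silyloxy group, which gives the 6,7 relationship of the trans-lactone; the ketone is not attacked in water.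

Step 15
Reactants: 26 (the C8 alcohol from step 14); 27 3-methylbutanoic anhydride
Product: 28 methyl (3R,4R,6R)-3-[(1R)-1-[(tert-butyldimethylsilyl)oxy]prop-2-en-1-yl]-6,10-dimethyl-4-[(3-methylbutanoyl)oxy]-2-methylidene-7-oxo-6-[(triethylsilyl)oxy]undec-10-enoate
Conditions: 27, DMAP, Et3N, CH2Cl2, 0 °C → rt
Reagents that add atoms: none
Why: DMAP-catalysed acyl transfer esterifies the only free hydroxyl with retention at C8 and blocks it before the lactone is closed (any C8–O/C1 hemiketal is in equilibrium with the open hydroxy ketone that is acylated).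

Step 16
Reactants: 28 (the isovalerate from step 15)
Product: 30 (1R,3R)-1-[(2R,3R)-2-ethenyl-4-methylidene-5-oxooxolan-3-yl]-3-hydroxy-3,7-dimethyl-4-oxooct-7-en-1-yl 3-methylbutanoate, via dihydroxy ester 29 (not isolated)
Conditions: HF·pyridine, THF, 0 °C → rt; then PPTS (cat.), toluene, 50 °C
Reagents that add atoms: none
Why: Acidic fluoride removes both silyl ethers and the freed C6 hydroxyl lactonises onto the methyl ester to give the trans-disubstituted α-methylene butanolide; C8 is blocked as its ester and the C10 hydroxyl is tertiary, so only one lactone can form.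

Step 17
Reactants: 30 (the butanolide diene from step 16)
Product: 31 (3aR,4R,6R,10Z,11aR)-6-hydroxy-6,10-dimethyl-3-methylidene-2,7-dioxo-2,3,3a,4,5,6,7,8,9,11a-decahydrocyclodeca[b]furan-4-yl 3-methylbutanoate (CNP0105188.1)
Conditions: second-generation Grubbs catalyst RuCl2(=CHPh)(PCy3)(H2IMes) (15 mol %), 1,4-benzoquinone (30 mol %), toluene (1 mM), 90 °C
Reagents that add atoms: none
Why: Ring-closing metathesis between the C6 vinyl group and the 1,1-disubstituted alkene closes the ten-membered ring with loss of ethene; the ring-cis (Z) trisubstituted alkene is the less strained outcome and the electron-poor methylene lactone does not take part.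

**Compound list**
1 | (S)-lactic acid | C[C@H](O)C(=O)O | starting material
2 | pivalaldehyde | CC(C)(C)C=O | starting material
3 | (2S,5S)-2-tert-butyl-5-methyl-1,3-dioxolan-4-one | C[C@@H]1O[C@H](C(C)(C)C)OC1=O | intermediate
4 | allyl bromide | C=CCBr | starting material
5 | lithium (2S)-2-tert-butyl-5-methyl-1,3-dioxol-4-olate (lithium enolate of 3) | CC1=C(O[Li])O[C@@H](C(C)(C)C)O1 | intermediate
6 | (2S,5R)-2-tert-butyl-5-methyl-5-(prop-2-en-1-yl)-1,3-dioxolan-4-one | C[C@]1(CC=C)O[C@H](C(C)(C)C)OC1=O | intermediate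
7 | (2S,5R)-2-tert-butyl-5-methyl-5-(1,2,4-trioxolan-3-ylmethyl)-1,3-dioxolan-4-one (ozonide) | C[C@]1(CC2OOCO2)O[C@H](C(C)(C)C)OC1=O | intermediate
8 | (2S,5R)-2-tert-butyl-5-methyl-5-(2-oxoethyl)-1,3-dioxolan-4-one | C[C@]1(CC=O)O[C@H](C(C)(C)C)OC1=O | intermediate
9 | (2S,5R)-2-tert-butyl-5-(2-hydroxyethyl)-5-methyl-1,3-dioxolan-4-one | C[C@]1(CCO)O[C@H](C(C)(C)C)OC1=O | intermediate
10 | (3R)-3-hydroxy-3-methyloxolan-2-one | C[C@@]1(O)CCOC1=O | intermediate
11 | (2R)-2,4-dihydroxy-N-methoxy-N,2-dimethylbutanamide | CON(C)C(=O)[C@](C)(O)CCO | intermediate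
12 | (2R)-N-methoxy-N,2-dimethyl-2,4-bis[(triethylsilyl)oxy]butanamide | CON(C)C(=O)[C@](C)(O[Si](CC)(CC)CC)CCO[Si](CC)(CC)CC | intermediate
13 | 4-bromo-2-methylbut-1-ene | C=C(C)CCBr | starting material
14 | (3-methylbut-3-en-1-yl)magnesium bromide | C=C(C)CC[Mg]Br | intermediate
15 | (6R)-2,6-dimethyl-6,8-bis[(triethylsilyl)oxy]oct-1-en-5-one | C=C(C)CCC(=O)[C@](C)(O[Si](CC)(CC)CC)CCO[Si](CC)(CC)CC | intermediate
16 | (3R)-3,7-dimethyl-4-oxo-3-[(triethylsilyl)oxy]oct-7-enal | C=C(C)CCC(=O)[C@](C)(O[Si](CC)(CC)CC)CC=O | intermediate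
17 | (2R)-but-3-ene-1,2-diol | C=C[C@@H](O)CO | starting material
18 | (2R)-1,2-bis[(tert-butyldimethylsilyl)oxy]but-3-ene | C=C[C@@H](O[Si](C)(C)C(C)(C)C)CO[Si](C)(C)C(C)(C)C | intermediate
19 | (2R)-2-[(tert-butyldimethylsilyl)oxy]but-3-en-1-ol | C=C[C@@H](O[Si](C)(C)C(C)(C)C)CO | intermediate
20 | (2R)-2-[(tert-butyldimethylsilyl)oxy]but-3-enal | C=C[C@@H](O[Si](C)(C)C(C)(C)C)C=O | intermediate
21 | methyl propiolate | C#CC(=O)OC | starting material
22 | methyl 2-[bis(2-methylpropyl)alumanyl]prop-2-enoate (vinylalane) | C=C(C(=O)OC)[Al](CC(C)C)CC(C)C | intermediate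
23 | methyl (4R)-4-[(tert-butyldimethylsilyl)oxy]-3-hydroxy-2-methylidenehex-5-enoate (3-epimer mixture) | C=C[C@@H](O[Si](C)(C)C(C)(C)C)C(O)C(=C)C(=O)OC | intermediate
24 | methyl (2Z,4R)-2-(bromomethyl)-4-[(tert-butyldimethylsilyl)oxy]hexa-2,5-dienoate | COC(=O)/C(CBr)=C/[C@H](O[Si](C)(C)C(C)(C)C)C=C | intermediate
25 | methyl (2Z,4R)-4-[(tert-butyldimethylsilyl)oxy]-2-[(dibromoindiganyl)methyl]hexa-2,5-dienoate (allylindium reagent, drawn as the dibromide) | COC(=O)/C(C[In](Br)Br)=C/[C@H](O[Si](C)(C)C(C)(C)C)C=C | intermediate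
26 | methyl (3R,4R,6R)-3-[(1R)-1-[(tert-butyldimethylsilyl)oxy]prop-2-en-1-yl]-4-hydroxy-6,10-dimethyl-2-methylidene-7-oxo-6-[(triethylsilyl)oxy]undec-10-enoate | C=C(C(=O)OC)[C@H]([C@H](O)C[C@@](C)(O[Si](CC)(CC)CC)C(=O)CCC(C)=C)[C@H](O[Si](C)(C)C(C)(C)C)C=C | intermediate
27 | 3-methylbutanoic anhydride (isovaleric anhydride) | CC(C)CC(=O)OC(=O)CC(C)C | starting material
28 | methyl (3R,4R,6R)-3-[(1R)-1-[(tert-butyldimethylsilyl)oxy]prop-2-en-1-yl]-6,10-dimethyl-4-[(3-methylbutanoyl)oxy]-2-methylidene-7-oxo-6-[(triethylsilyl)oxy]undec-10-enoate | C=C(C(=O)OC)[C@H]([C@H](OC(=O)CC(C)C)C[C@@](C)(O[Si](CC)(CC)CC)C(=O)CCC(C)=C)[C@H](O[Si](C)(C)C(C)(C)C)C=C | intermediate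
29 | methyl (3S,4R,6R)-6-hydroxy-3-[(1R)-1-hydroxyprop-2-en-1-yl]-6,10-dimethyl-4-[(3-methylbutanoyl)oxy]-2-methylidene-7-oxoundec-10-enoate | C=C(C(=O)OC)[C@H]([C@H](OC(=O)CC(C)C)C[C@@](C)(O)C(=O)CCC(C)=C)[C@H](O)C=C | intermediate
30 | (1R,3R)-1-[(2R,3R)-2-ethenyl-4-methylidene-5-oxooxolan-3-yl]-3-hydroxy-3,7-dimethyl-4-oxooct-7-en-1-yl 3-methylbutanoate | C=C1C(=O)O[C@H](C=C)[C@H]1[C@H](OC(=O)CC(C)C)C[C@@](C)(O)C(=O)CCC(C)=C | intermediate
31 | (3aR,4R,6R,10Z,11aR)-6-hydroxy-6,10-dimethyl-3-methylidene-2,7-dioxo-2,3,3a,4,5,6,7,8,9,11a-decahydrocyclodeca[b]furan-4-yl 3-methylbutanoate | C=C1C(=O)O[C@@H]2/C=C(/C)CCC(=O)[C@](C)(O)C[C@@H](OC(=O)CC(C)C)[C@@H]12 | target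

**Step count**
Total: 17 steps. Longest linear sequence: 12 steps (steps 1–8, then 14–17).

**Three steps most likely to fail, with fallbacks**

Step 14 (face selectivity of the Barbier allylation). The 7,8-syn outcome of a (Z)-2-(bromomethyl)-2-enoate is dependable, but the sense of induction by the C6 silyloxy centre is a prediction, not a precedent-backed certainty. If the aldehyde adds syn to the silyloxy group, the antipodal bromide is used and the lactone is closed with inversion at C6. The fallback sets out from 16. The partner is made from bought (S)-but-3-ene-1,2-diol as in steps 9–13, through the bis-silyl ether F3, the primary alcohol F4 and the aldehyde F5. Allyl propiolate replaces 21, so that the vinylalane F6 gives the allyl ester adduct F7 and, with NBS/Me2S, the (2Z,4S)-allyl ester bromide F8. Indium in THF/H2O converts F8 into the allylindium reagent F9, which adds to 16 to give the C6-epimeric adduct F10. Acylation with 27 gives the isovalerate F11. Pd(PPh3)4 and morpholine remove the allyl ester to give the acid F12, and HF·pyridine gives the dihydroxy acid F13. Mitsunobu lactonisation (PPh3, DIAD, THF, 0 °C) then closes the butanolide with inversion at the allylic C6 carbinol and comes back to the route at 30.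

Step 17 (ring-closing metathesis to a ten-membered ring with a trisubstituted alkene). Oligomerisation, slow reaction at the 1,1-disubstituted alkene or E/Z mixtures are possible. The fallback closes the carbocycle before the lactone, on a substrate that is not constrained by the trans-fused butanolide. It sets out from 28, which under the same catalyst at high dilution gives the silyl-protected cyclodecene ester F14. HF·pyridine followed by catalytic PPTS then gives, through the dihydroxy ester F15, the lactone, so that the fallback comes back to the route at 31.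

Step 12 (addition of the α-aluminoacrylate to the epimerisable aldehyde). If the configuration at the silyloxy carbon erodes or conversion is poor, the same adduct is built by a low-temperature aldol and elimination. The fallback sets out from 20, which reacts with the lithium enolate of methyl 3-(dimethylamino)propanoate (LiN(iPr)2, THF, −78 °C) to give the amino alcohol F1. Methylation with MeI gives the trimethylammonium iodide F2, and elimination of trimethylamine with DBU in CH2Cl2 comes back to the route at 23.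

**Further compounds**
F1 | step 12 | methyl (4R)-4-[(tert-butyldimethylsilyl)oxy]-2-[(dimethylamino)methyl]-3-hydroxyhex-5-enoate (diastereomer mixture) | C=C[C@@H](O[Si](C)(C)C(C)(C)C)C(O)C(CN(C)C)C(=O)OC
F2 | step 12 | [(4R)-4-[(tert-butyldimethylsilyl)oxy]-3-hydroxy-2-(methoxycarbonyl)hex-5-en-1-yl]trimethylammonium iodide | C=C[C@@H](O[Si](C)(C)C(C)(C)C)C(O)C(C[N+](C)(C)C)C(=O)OC.[I-]
F3 | step 14 | (2S)-1,2-bis[(tert-butyldimethylsilyl)oxy]but-3-ene | C=C[C@H](O[Si](C)(C)C(C)(C)C)CO[Si](C)(C)C(C)(C)C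
F4 | step 14 | (2S)-2-[(tert-butyldimethylsilyl)oxy]but-3-en-1-ol | C=C[C@H](O[Si](C)(C)C(C)(C)C)CO
F5 | step 14 | (2S)-2-[(tert-butyldimethylsilyl)oxy]but-3-enal | C=C[C@H](O[Si](C)(C)C(C)(C)C)C=O
F6 | step 14 | prop-2-en-1-yl 2-[bis(2-methylpropyl)alumanyl]prop-2-enoate | C=CCOC(=O)C(=C)[Al](CC(C)C)CC(C)C
F7 | step 14 | prop-2-en-1-yl (4S)-4-[(tert-butyldimethylsilyl)oxy]-3-hydroxy-2-methylidenehex-5-enoate (3-epimer mixture) | C=CCOC(=O)C(=C)C(O)[C@@H](O[Si](C)(C)C(C)(C)C)C=C
F8 | step 14 | prop-2-en-1-yl (2Z,4S)-2-(bromomethyl)-4-[(tert-butyldimethylsilyl)oxy]hexa-2,5-dienoate | C=CCOC(=O)/C(CBr)=C/[C@@H](O[Si](C)(C)C(C)(C)C)C=C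
F9 | step 14 | prop-2-en-1-yl (2Z,4S)-4-[(tert-butyldimethylsilyl)oxy]-2-[(dibromoindiganyl)methyl]hexa-2,5-dienoate | C=CCOC(=O)/C(C[In](Br)Br)=C/[C@@H](O[Si](C)(C)C(C)(C)C)C=C
F10 | step 14 | prop-2-en-1-yl (3R,4R,6R)-3-[(1S)-1-[(tert-butyldimethylsilyl)oxy]prop-2-en-1-yl]-4-hydroxy-6,10-dimethyl-2-methylidene-7-oxo-6-[(triethylsilyl)oxy]undec-10-enoate | C=CCOC(=O)C(=C)[C@H]([C@H](O)C[C@@](C)(O[Si](CC)(CC)CC)C(=O)CCC(C)=C)[C@@H](O[Si](C)(C)C(C)(C)C)C=C
F11 | step 14 | prop-2-en-1-yl (3R,4R,6R)-3-[(1S)-1-[(tert-butyldimethylsilyl)oxy]prop-2-en-1-yl]-6,10-dimethyl-4-[(3-methylbutanoyl)oxy]-2-methylidene-7-oxo-6-[(triethylsilyl)oxy]undec-10-enoate | C=CCOC(=O)C(=C)[C@H]([C@H](OC(=O)CC(C)C)C[C@@](C)(O[Si](CC)(CC)CC)C(=O)CCC(C)=C)[C@@H](O[Si](C)(C)C(C)(C)C)C=C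
F12 | step 14 | (3R,4R,6R)-3-[(1S)-1-[(tert-butyldimethylsilyl)oxy]prop-2-en-1-yl]-6,10-dimethyl-4-[(3-methylbutanoyl)oxy]-2-methylidene-7-oxo-6-[(triethylsilyl)oxy]undec-10-enoic acid | OC(=O)C(=C)[C@H]([C@H](OC(=O)CC(C)C)C[C@@](C)(O[Si](CC)(CC)CC)C(=O)CCC(C)=C)[C@@H](O[Si](C)(C)C(C)(C)C)C=C
F13 | step 14 | (3S,4R,6R)-6-hydroxy-3-[(1S)-1-hydroxyprop-2-en-1-yl]-6,10-dimethyl-4-[(3-methylbutanoyl)oxy]-2-methylidene-7-oxoundec-10-enoic acid | OC(=O)C(=C)[C@H]([C@H](OC(=O)CC(C)C)C[C@@](C)(O)C(=O)CCC(C)=C)[C@@H](O)C=C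
F14 | step 17 | methyl 2-[(1R,2R,3Z,8R,10R)-2-[(tert-butyldimethylsilyl)oxy]-4,8-dimethyl-10-[(3-methylbutanoyl)oxy]-7-oxo-8-[(triethylsilyl)oxy]cyclodec-3-en-1-yl]prop-2-enoate | C=C(C(=O)OC)[C@@H]1[C@H](OC(=O)CC(C)C)C[C@@](C)(O[Si](CC)(CC)CC)C(=O)CC/C(C)=C\[C@H]1O[Si](C)(C)C(C)(C)C
F15 | step 17 | methyl 2-[(1S,2R,3Z,8R,10R)-2,8-dihydroxy-4,8-dimethyl-10-[(3-methylbutanoyl)oxy]-7-oxocyclodec-3-en-1-yl]prop-2-enoate | C=C(C(=O)OC)[C@@H]1[C@H](OC(=O)CC(C)C)C[C@@](C)(O)C(=O)CC/C(C)=C\[C@H]1O
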